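**Retrosynthetic overview**

1. Target 15 ⇐ hydrogenolysis of three aryl benzyl ethers (14) ⇐ diacetylation of syn-diol 13 ⇐ 1,3-syn reduction of β-hydroxy ketone 11, in which the C5 carbinol sets the C3 carbinol.
2. Key disconnection: the bond from benzylic C1 to the catechol ring, made by palladium-catalysed ring-opening arylation of cyclopropanol 8 with aryl bromide 9 (a homoenolate, polarity-reversed coupling) to give ketone 10.
3. Enabling feature: C1 stands β to the oxygen-bearing C3, so with C3 at the ketone level C1 is a homoenolate carbon. C1, C2 and C3 are stored as a temporary cyclopropanol ring, whose strain-driven opening hands C1 to palladium and unveils the C3 carbonyl needed for the syn reduction.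
4. Cyclopropanol 8 ⇐ Kulinkovich reaction of silylated β-hydroxy ester 7 ⇐ Noyori hydrogenation of β-keto ester 5 (sets C5) ⇐ dianion alkylation of methyl acetoacetate 3 with benzylic bromide 2.
5. Rings: both benzene rings are bought; the only ring built is the temporary cyclopropane (step 5), which is opened again in step 6.

Key step: step 6

Remark: the heptane chain is numbered from the catechol end (C1) to the guaiacyl end (C7) throughout; in this numbering the target is the (3S,5R) syn-diacetate. Compounds 1, 3 and 9 are taken as catalogue materials.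

**Route**

Step 1
Reactants: 1 4-(benzyloxy)-3-methoxybenzyl alcohol
Product: 2 4-(benzyloxy)-3-methoxybenzyl bromide
Conditions: PBr3 (0.4 equiv), Et2O, 0 °C; used directly
Reagents that add atoms: phosphorus tribromide, BrP(Br)Br
Why: Conversion of an electron-rich benzylic alcohol into its bromide through the phosphite ester (alcohol-to-bromide substitution with PBr3) should be fast and clean at 0 °C, and the labile bromide is used at once.

Step 2
Reactants: 2 4-(benzyloxy)-3-methoxybenzyl bromide; 3 methyl acetoacetate
Product: 5 methyl 5-[4-(benzyloxy)-3-methoxyphenyl]-3-oxopentanoate, via methyl acetoacetate dianion 4 (not isolated)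
Conditions: 3, NaH, THF, 0 °C; n-BuLi, 0 °C; then 2, 0 °C → rt; aq. HCl quench
Reagents that add atoms: sodium hydride, [Na+].[H-], and n-butyllithium, [Li]CCCC (both supply only the counter-ions of 4; no reagent atoms remain in 5)
Why: Weiler dianion alkylation, in which the dianion reacts at its more basic terminal carbon with the reactive benzylic bromide and the product stays protected as its enolate, so mono-alkylation at the methyl terminus should dominate.

Step 3
Reactants: 5 methyl 5-[4-(benzyloxy)-3-methoxyphenyl]-3-oxopentanoate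
Product: 6 methyl (3R)-5-[4-(benzyloxy)-3-methoxyphenyl]-3-hydroxypentanoate
Conditions: [RuCl(p-cymene)((R)-BINAP)]Cl (1 mol%), H2 (30 atm), MeOH, 50 °C
Reagents that add atoms: none
Why: Noyori asymmetric hydrogenation of a β-keto ester, in which the ester carbonyl chelates ruthenium and the (R)-BINAP ligand directs hydride to one ketone face, should set the (3R) carbinol (the future C5 of the heptane) while the aryl benzyl ether is inert to this homogeneous catalyst.

Step 4
Reactants: 6 methyl (3R)-5-[4-(benzyloxy)-3-methoxyphenyl]-3-hydroxypentanoate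
Product: 7 methyl (3R)-5-[4-(benzyloxy)-3-methoxyphenyl]-3-[(tert-butyldimethylsilyl)oxy]pentanoate
Conditions: TBSCl, imidazole, DMF, rt
Reagents that add atoms: tert-butyldimethylsilyl chloride, CC(C)(C)[Si](C)(C)Cl
Why: Standard imidazole-mediated silylation masks the secondary alcohol so that it neither quenches the Grignard reagent in step 5 nor binds palladium in step 6.

Step 5
Reactants: 7 methyl (3R)-5-[4-(benzyloxy)-3-methoxyphenyl]-3-[(tert-butyldimethylsilyl)oxy]pentanoate
Product: 8 1-[(2R)-4-[4-(benzyloxy)-3-methoxyphenyl]-2-[(tert-butyldimethylsilyl)oxy]butyl]cyclopropan-1-ol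
Conditions: Ti(OiPr)4 (0.3 equiv), EtMgBr (3 equiv, slow addition), THF, 0 °C → rt; aq. NH4Cl
Reagents that add atoms: ethylmagnesium bromide, CC[Mg]Br
Why: Kulinkovich cyclopropanation, in which the titanacyclopropane formed from EtMgBr and Ti(OiPr)4 acts as a 1,2-dicarbanion equivalent that adds twice to the ester carbonyl, should give the 1-substituted cyclopropanol without touching the silyl ether, the aryl ethers or the remote stereocenter.

Step 6
Reactants: 8 1-[(2R)-4-[4-(benzyloxy)-3-methoxyphenyl]-2-[(tert-butyldimethylsilyl)oxy]butyl]cyclopropan-1-ol; 9 1,2-bis(benzyloxy)-4-bromobenzene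
Product: 10 (5R)-1-[3,4-bis(benzyloxy)phenyl]-7-[4-(benzyloxy)-3-methoxyphenyl]-5-[(tert-butyldimethylsilyl)oxy]heptan-3-one
Conditions: Pd(OAc)2 (5 mol%), XPhos (10 mol%), Cs2CO3 (2 equiv), toluene, 80 °C
Reagents that add atoms: none
Why: Pd(OAc)2 and XPhos give zerovalent palladium, which inserts into the C–Br bond of 9; carbonate-assisted exchange places the tertiary cyclopropanol oxygen of 8 on divalent palladium, strain-driven β-carbon elimination opens the three-membered ring to a β-palladated ketone (a palladium homoenolate with C1 on the metal and C3 now a carbonyl), and C(sp3)–C(sp2) reductive elimination forms the C1–aryl bond. The closest known reaction type is the palladium-catalysed ring-opening cross-coupling of 1-alkylcyclopropanols with aryl bromides to give β-aryl ketones. It is a polarity-reversed union, because the β-carbon of a ketone and the ipso carbon of an aryl halide are both electrophilic in their ordinary guise and the cyclopropanol turns the former into a nucleophile. No ring is closed (the temporary C1–C2–C3 ring is opened) and no stereocenter is created; the C5 silyloxy stereocenter lies β to the new carbonyl, carries no acidic hydrogen and should pass unchanged. The step needs reductive elimination to outrun β-hydride elimination of the homoenolate (which would give the vinyl ketone), and the bulky electron-rich biarylphosphine together with carbonyl chelation of the alkylpalladium should secure this; ring-opening regiochemistry is no issue because the two ring CH2 groups of a 1-monosubstituted cyclopropanol are constitutionally equivalent. The heterogeneous carbonate base in toluene should be too weak to eliminate the β-silyloxy group.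

Step 7
Reactants: 10 (5R)-1-[3,4-bis(benzyloxy)phenyl]-7-[4-(benzyloxy)-3-methoxyphenyl]-5-[(tert-butyldimethylsilyl)oxy]heptan-3-one
Product: 11 (5R)-1-[3,4-bis(benzyloxy)phenyl]-7-[4-(benzyloxy)-3-methoxyphenyl]-5-hydroxyheptan-3-one
Conditions: aq. HF (48%), MeCN, 0 °C → rt
Reagents that add atoms: none
Why: Acidic fluoride desilylation avoids the basic conditions that could trigger retro-aldol cleavage or β-elimination of the aldol-type product, and aryl benzyl ethers are stable to HF in acetonitrile.

Step 8
Reactants: 11 (5R)-1-[3,4-bis(benzyloxy)phenyl]-7-[4-(benzyloxy)-3-methoxyphenyl]-5-hydroxyheptan-3-one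
Product: 13 (3S,5R)-1-[3,4-bis(benzyloxy)phenyl]-7-[4-(benzyloxy)-3-methoxyphenyl]heptane-3,5-diol, via diethylboron chelate 12 (not isolated)
Conditions: Et2BOMe (1.1 equiv), THF/MeOH (4:1), −78 °C; NaBH4, −78 °C; hydrolytic work-up (aq. NaHCO3)
Reagents that add atoms: diethylmethoxyborane, CCB(CC)OC (its Et2B group is held in 12 only; no reagent atoms other than hydrogen remain in 13)
Why: Narasaka–Prasad reduction, in which Et2BOMe locks the β-hydroxy ketone as a six-membered boron chelate and external hydride attacks axially, should let the existing (5R) carbinol set the new C3 carbinol syn, that is (3S).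

Step 9
Reactants: 13 (3S,5R)-1-[3,4-bis(benzyloxy)phenyl]-7-[4-(benzyloxy)-3-methoxyphenyl]heptane-3,5-diol
Product: 14 (3S,5R)-1-[3,4-bis(benzyloxy)phenyl]-7-[4-(benzyloxy)-3-methoxyphenyl]heptane-3,5-diyl diacetate
Conditions: Ac2O, pyridine, DMAP (cat.), CH2Cl2, rt
Reagents that add atoms: acetic anhydride, CC(=O)OC(C)=O
Why: DMAP-catalysed acylation of two unhindered secondary alcohols with acetic anhydride is reliable and installs both acetates of the target in one operation with retention at both carbinols.

Step 10
Reactants: 14 (3S,5R)-1-[3,4-bis(benzyloxy)phenyl]-7-[4-(benzyloxy)-3-methoxyphenyl]heptane-3,5-diyl diacetate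
Product: 15 (3S,5R)-1-(3,4-dihydroxyphenyl)-7-(4-hydroxy-3-methoxyphenyl)heptane-3,5-diyl diacetate
Conditions: H2 (1 atm), 10% Pd/C, EtOAc/MeOH, rt; filtration and concentration under argon
Reagents that add atoms: none
Why: Heterogeneous hydrogenolysis of the three aryl benzyl ethers should proceed under mild neutral conditions that leave the two secondary, non-benzylic acetates and both stereocenters untouched, so the air-sensitive catechol is released only at the end.

**Compound list**

1 | 4-(benzyloxy)-3-methoxybenzyl alcohol | COc1cc(CO)ccc1OCc1ccccc1 | starting material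
2 | 4-(benzyloxy)-3-methoxybenzyl bromide | COc1cc(CBr)ccc1OCc1ccccc1 | intermediate
3 | methyl acetoacetate | COC(=O)CC(C)=O | starting material
4 | methyl acetoacetate dianion (sodium lithium salt) | [Na+].[Li+].[CH2-]C(=O)[CH-]C(=O)OC | intermediate
5 | methyl 5-[4-(benzyloxy)-3-methoxyphenyl]-3-oxopentanoate | COC(=O)CC(=O)CCc1ccc(OCc2ccccc2)c(OC)c1 | intermediate
6 | methyl (3R)-5-[4-(benzyloxy)-3-methoxyphenyl]-3-hydroxypentanoate | COc1cc(CC[C@H](CC(=O)OC)O)ccc1OCc1ccccc1 | intermediate
7 | methyl (3R)-5-[4-(benzyloxy)-3-methoxyphenyl]-3-[(tert-butyldimethylsilyl)oxy]pentanoate | COc1cc(CC[C@H](CC(=O)OC)O[Si](C)(C)C(C)(C)C)ccc1OCc1ccccc1 | intermediate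
8 | 1-[(2R)-4-[4-(benzyloxy)-3-methoxyphenyl]-2-[(tert-butyldimethylsilyl)oxy]butyl]cyclopropan-1-ol | COc1cc(CC[C@H](CC2(O)CC2)O[Si](C)(C)C(C)(C)C)ccc1OCc1ccccc1 | intermediate
9 | 1,2-bis(benzyloxy)-4-bromobenzene | Brc1ccc(OCc2ccccc2)c(OCc2ccccc2)c1 | starting material
10 | (5R)-1-[3,4-bis(benzyloxy)phenyl]-7-[4-(benzyloxy)-3-methoxyphenyl]-5-[(tert-butyldimethylsilyl)oxy]heptan-3-one | COc1cc(CC[C@H](CC(=O)CCc2ccc(OCc3ccccc3)c(OCc3ccccc3)c2)O[Si](C)(C)C(C)(C)C)ccc1OCc1ccccc1 | intermediate
11 | (5R)-1-[3,4-bis(benzyloxy)phenyl]-7-[4-(benzyloxy)-3-methoxyphenyl]-5-hydroxyheptan-3-one | COc1cc(CC[C@H](CC(=O)CCc2ccc(OCc3ccccc3)c(OCc3ccccc3)c2)O)ccc1OCc1ccccc1 | intermediate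
12 | diethylboron chelate (O-diethylboryl derivative) of 11 | COc1cc(CC[C@H](CC(=O)CCc2ccc(OCc3ccccc3)c(OCc3ccccc3)c2)OB(CC)CC)ccc1OCc1ccccc1 | intermediate
13 | (3S,5R)-1-[3,4-bis(benzyloxy)phenyl]-7-[4-(benzyloxy)-3-methoxyphenyl]heptane-3,5-diol (syn) | COc1cc(CC[C@H](C[C@H](CCc2ccc(OCc3ccccc3)c(OCc3ccccc3)c2)O)O)ccc1OCc1ccccc1 | intermediate
14 | (3S,5R)-1-[3,4-bis(benzyloxy)phenyl]-7-[4-(benzyloxy)-3-methoxyphenyl]heptane-3,5-diyl diacetate | COc1cc(CC[C@H](C[C@H](CCc2ccc(OCc3ccccc3)c(OCc3ccccc3)c2)OC(C)=O)OC(C)=O)ccc1OCc1ccccc1 | intermediate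
15 | (3S,5R)-1-(3,4-dihydroxyphenyl)-7-(4-hydroxy-3-methoxyphenyl)heptane-3,5-diyl diacetate | COc1cc(CC[C@H](C[C@H](CCc2ccc(O)c(O)c2)OC(C)=O)OC(C)=O)ccc1O | target

**Step count and risks**

Total step count: 10. Longest linear sequence: 10 steps (1 → 15); aryl bromide 9 is bought and enters at step 6.

Steps most likely to fail:

Step 6 (key step). β-Hydride elimination of the palladium homoenolate may outrun reductive elimination, and base-induced β-elimination of the silyloxy group may erode the product. The fallback sets out from 8 and comes back at 10. The ring is opened oxidatively on purpose: Pd(OAc)2 (cat.), pyridine, O2 (1 atm), toluene, 80 °C should convert 8 by β-carbon elimination and β-hydride elimination into the vinyl ketone (5R)-7-[4-(benzyloxy)-3-methoxyphenyl]-5-[(tert-butyldimethylsilyl)oxy]hept-1-en-3-one F1. A Hayashi–Miyaura conjugate addition of commercial 3,4-bis(benzyloxy)phenylboronic acid ([Rh(OH)(cod)]2, dioxane/H2O, 40 °C, no added base) should then form the same C1–aryl bond under near-neutral conditions and give 10.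

Step 5. Direct Grignard addition to the ester may compete with the titanium-mediated cyclopropanation, and catalyst turnover may be incomplete. The fallback sets out from 7 and comes back at 10, bypassing the cyclopropanol. i-Bu2AlH (CH2Cl2, −78 °C) should reduce 7 to the aldehyde (3R)-5-[4-(benzyloxy)-3-methoxyphenyl]-3-[(tert-butyldimethylsilyl)oxy]pentanal F2. Vinylmagnesium bromide (THF, −78 °C) should give the allylic alcohol (5R)-7-[4-(benzyloxy)-3-methoxyphenyl]-5-[(tert-butyldimethylsilyl)oxy]hept-1-en-3-ol F3 as a mixture of C3 epimers, which is of no consequence because C3 becomes a carbonyl. A Heck reaction of F3 with 9 (Pd(OAc)2, P(t-Bu)3·HBF4, Cy2NMe, dioxane, 70 °C) should add the aryl group to the terminal alkene carbon and, after β-hydride elimination towards the carbinol and enol–keto tautomerisation, deliver ketone 10.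

Step 8. Incomplete boron chelation would erode the 1,3-syn induction in the hydride delivery. The fallback sets out from 11 and comes back at 14, so that step 9 is not needed. An Evans–Tishchenko reduction (SmI2 cat., acetaldehyde, THF, −10 °C) should transfer hydride within the samarium-bound hemiacetal to give the 1,3-anti monoacetate (3R,5R)-1-[3,4-bis(benzyloxy)phenyl]-7-[4-(benzyloxy)-3-methoxyphenyl]-3-hydroxyheptan-5-yl acetate F4, in which the original C5 oxygen carries the acetyl group and the new C3 hydroxyl is free. Mitsunobu inversion of that free carbinol with acetic acid (PPh3, DIAD, THF, 0 °C → rt) should then give the syn-diacetate 14.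

**Further compounds**

F1 | step 6 | (5R)-7-[4-(benzyloxy)-3-methoxyphenyl]-5-[(tert-butyldimethylsilyl)oxy]hept-1-en-3-one | COc1cc(CC[C@H](CC(=O)C=C)O[Si](C)(C)C(C)(C)C)ccc1OCc1ccccc1
F2 | step 5 | (3R)-5-[4-(benzyloxy)-3-methoxyphenyl]-3-[(tert-butyldimethylsilyl)oxy]pentanal | COc1cc(CC[C@H](CC=O)O[Si](C)(C)C(C)(C)C)ccc1OCc1ccccc1
F3 | step 5 | (5R)-7-[4-(benzyloxy)-3-methoxyphenyl]-5-[(tert-butyldimethylsilyl)oxy]hept-1-en-3-ol (C3 epimer mixture) | COc1cc(CC[C@H](CC(O)C=C)O[Si](C)(C)C(C)(C)C)ccc1OCc1ccccc1
F4 | step 8 | (3R,5R)-1-[3,4-bis(benzyloxy)phenyl]-7-[4-(benzyloxy)-3-methoxyphenyl]-3-hydroxyheptan-5-yl acetate | COc1cc(CC[C@H](C[C@@H](CCc2ccc(OCc3ccccc3)c(OCc3ccccc3)c2)O)OC(C)=O)ccc1OCc1ccccc1
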